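**Percent misleads.** A falling percent is easily read as a reaction that worsens with charge. At 4.00 h the north-west run shows less target in percent than the south-west run, 14 % against 29 %, yet it holds more in molar terms, 0.308 M against 0.0725 M.

| flask | starting material | gas | remark | time |
|---|---|---|---|---|
| south-west | 0.25 M | 82 mM (held) | run made earlier |  |
| west | 0.66 M | 82 mM (held) | run made earlier |  |
| north-west | 2.2 M | 82 mM (held) | run made earlier |  |
| theta | 0.20 M | 82 mM (held) |  | 5.0 h |
| alpha | 1.2 M | 82 mM (held) |  | 5.0 h |
| delta | 1.0 M | 82 mM (held) |  | 5.0 h |
| eta | 0.63 M | 82 mM (held) |  | 5.0 h |
| epsilon | 2.0 M | 82 mM (held) |  | 5.0 h |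

| south-west: time / h | south-west: target / % | west: time / h | west: target / % | north-west: time / h | north-west: target / % |
|---|---|---|---|---|---|
| 0.333 | 1 | 0.333 | 2 | 0.250 | 0 |
| 0.833 | 1 | 0.833 | 0 | 0.500 | 0 |
| 1.50 | 6 | 1.50 | 4 | 1.00 | 1 |
| 2.50 | 14 | 2.50 | 11 | 2.00 | 5 |
| 4.00 | 29 | 4.00 | 25 | 4.00 | 14 |

(standard deviation of a reading: 1.5 percentage points)

- the numbers in the tables scatter by 1.5 percentage points (one standard deviation)
- at the start none of the gas is in solution

- the flasks put in order of amount of target, in percent of the starting material charged, best first, at 5.0 h (theta / alpha / delta / eta / epsilon)
- the amount of target, in percent of the starting material charged of the flask you put first, at 5.0 h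
- the amount of target, in percent of the starting material charged of the flask you put last, at 5.0 h

**Fast gas.** In the first extreme, dissolved gas stands at saturation, 82 mM, from the start. Starting material then goes pseudo-first-order, and the percent at a given time is one value, D, for any charge S.

**Slow gas.** In the second extreme, dissolved gas reacts as soon as it enters. Each litre receives a fixed amount per hour, molar target is the same for any charge, and the percent falls as 1/S.

**Between them.** From the south-west run to the north-west run the charge rises 8.80 times while the percent at 4.00 h falls 2.07 times, so these runs lie between the extremes. Adding the two hindrances gives the percent y = D/(1 + S/C). These two scattered readings then give 1.57 M for C, the crossing charge, where the two hindrances weigh equally.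

**Own reckoning.** The last south-west slope, extended to 5.0 h, multiplies the percent by 1.34, taken here as the same for every charge. The percent falls as the charge rises, so theta comes first with 40.1 % and epsilon last with 19.9 %.

The forecast gives theta > eta > delta > alpha > epsilon, with 40 % and 20 %, on the grounds that “Percent yield falls as starting material rises, while absolute output still rises”.

**The flask.** The simulation gives theta > eta > delta > alpha > epsilon, with 36.4 % and 17.7 %.

    starting material + coupling partner → intermediate + by-product (k = 4.30 /M/h)
    intermediate → target (k = 0.450 /h)
    intermediate → side product (k = 0.300 /h)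
    gas ⇌ coupling partner, rate k4*(csat - [coupling partner]) (kL = 2.80 /h)
    2 starting material → self-condensation product (k = 7.50 × 10⁻⁴ /M/h)

At 5.00 h coupling partner stands at 0.0757 M in theta and 0.0287 M in epsilon, with saturation at 82 mM. Used as a ratio, which needs no time factor, C carries theta's value to 18.1 % for epsilon.

**A neighbour.** For theta's flask charged with 0.50 M, the same ratio gives 31.1 %. The computed flask holds 31.9 %.

The data were computed for an exercise, noise included.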